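The route cuts ring A itself, not the hindered diaryl ether bond. Ring A bears oxygen at C2 and C4, the carboxyl at C1 and the heptyl chain at C6. A 1,3-dioxygenated cyclohexa-1,3-diene and a 2-alkynoate deliver exactly this pattern. The ether oxygen is therefore joined to the ring B phenol while C2 is still the beta carbon of a chloroenone. Kinetic silylation then gives the 1-aryloxy-3-silyloxydiene. Heated with benzyl dec-2-ynoate, it forms C1–C2 and C5–C6. The bicyclic adduct expels ethylene, so the complete arene appears in one operation. Ring B is made from 5-heptylresorcinol by formylation, Baeyer–Villiger oxidation and carboxylation.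

Key step: step 13

Numbering: ring A has C1 carboxyl, C2 aryloxy, C4 methoxy and C6 heptyl. Ring B has C1 carboxyl, C2 hydroxyl, C3 H, C4 aryloxy, C5 methoxy and C6 heptyl.
Assumption: 5-heptylbenzene-1,3-diol is bought as a catalogue compound; the target is achiral, and the only stereogenic atoms in the route (the bridgeheads of racemic 20) are erased within the same step.

Step 1
Reactants: 1 5-heptylbenzene-1,3-diol (5-heptylresorcinol)
Product: 3 2-heptyl-4,6-dihydroxybenzaldehyde, via aryl iminium salt 2 (not isolated)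
Conditions: POCl3, DMF, 0 °C to rt; then H2O, 50 °C
Reagents that add atoms: N,N-dimethylformamide CN(C)C=O; water O
Why: Vilsmeier–Haack formylation of a 5-alkylresorcinol should occur at C4, para to one hydroxyl and ortho to the other, not at the crowded C2 between the hydroxyls, and hydrolysis of 2 releases the aldehyde.

Step 2
Reactants: 3 2-heptyl-4,6-dihydroxybenzaldehyde
Product: 4 4-(benzyloxy)-2-heptyl-6-hydroxybenzaldehyde
Conditions: BnBr (1.05 equiv), K2CO3 (1.1 equiv), acetone, reflux
Reagents that add atoms: benzyl bromide BrCc1ccccc1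
Why: Williamson ether synthesis in which the hydroxyl next to the formyl group is held in an intramolecular hydrogen bond, so one equivalent of base and halide should reach only the more acidic para hydroxyl, the future ring B C2 oxygen.

Step 3
Reactants: 4 4-(benzyloxy)-2-heptyl-6-hydroxybenzaldehyde
Product: 5 4-(benzyloxy)-2-heptyl-6-(methoxymethoxy)benzaldehyde
Conditions: MeOCH2Cl, K2CO3, DMF, 0 °C to rt
Reagents that add atoms: chloromethyl methyl ether COCCl
Why: Methoxymethyl ether formation by O-alkylation with an alpha-chloro ether gives an acetal that resists peracid, carbonate and n-BuLi, cannot migrate to a neighbouring phenoxide as an acyl or silyl group could, and is orthogonal to benzyl.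

Step 4
Reactants: 5 4-(benzyloxy)-2-heptyl-6-(methoxymethoxy)benzaldehyde
Product: 7 4-(benzyloxy)-2-heptyl-6-(methoxymethoxy)phenol, via aryl formate 6 (not isolated)
Conditions: mCPBA, CH2Cl2, 0 °C to rt; then K2CO3 (cat.), MeOH, rt
Reagents that add atoms: 3-chloroperoxybenzoic acid O=C(OO)c1cccc(Cl)c1
Why: Baeyer–Villiger oxidation in its Dakin-type mode, where the aryl group with alkoxy donors ortho and para migrates in preference to hydrogen, and formate 6 is then cleaved by transesterification that leaves both ethers alone.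

Step 5
Reactants: 7 4-(benzyloxy)-2-heptyl-6-(methoxymethoxy)phenol
Product: 8 5-(benzyloxy)-1-heptyl-2-methoxy-3-(methoxymethoxy)benzene
Conditions: MeI, K2CO3, DMF, rt
Reagents that add atoms: iodomethane CI
Why: Williamson methylation of the only free phenol fixes the ring B C5 methoxy group, and the small electrophile copes with the two ortho substituents.

Step 6
Reactants: 8 5-(benzyloxy)-1-heptyl-2-methoxy-3-(methoxymethoxy)benzene
Product: 9 1-(benzyloxy)-2-bromo-3-heptyl-4-methoxy-5-(methoxymethoxy)benzene
Conditions: NBS (1.0 equiv), MeCN, 0 °C, dark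
Reagents that add atoms: N-bromosuccinimide O=C1CCC(=O)N1Br
Why: Electrophilic aromatic bromination should take the free position para to the methoxymethoxy group and ortho to the benzyloxy group, as in 1,2,4-trialkoxybenzenes and 3,5-dialkoxyalkylbenzenes, while the site between two alkoxy groups stays untouched and the polar medium suppresses benzylic radical bromination.

Step 7
Reactants: 9 1-(benzyloxy)-2-bromo-3-heptyl-4-methoxy-5-(methoxymethoxy)benzene
Product: 11 benzyl 2-(benzyloxy)-6-heptyl-5-methoxy-4-(methoxymethoxy)benzoate, via aryllithium 10 (not isolated)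
Conditions: n-BuLi, THF, −78 °C; then cannulated into ClCO2Bn (2 equiv), THF, −78 °C
Reagents that add atoms: benzyl chloroformate O=C(Cl)OCc1ccccc1
Why: Bromine–lithium exchange outruns deprotonation at −78 °C, and acylation of 10 by inverse addition to a chloroformate should stop at the ester because two ortho substituents shield its carbonyl group.

Step 8
Reactants: 11 benzyl 2-(benzyloxy)-6-heptyl-5-methoxy-4-(methoxymethoxy)benzoate
Product: 12 benzyl 2-(benzyloxy)-6-heptyl-4-hydroxy-5-methoxybenzoate (ring B phenol)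
Conditions: HCl (cat.), MeOH–THF, 40 °C
Reagents that add atoms: none
Why: Acid-catalysed acetal exchange removes the methoxymethyl group, while the benzyl ether is inert and the di-ortho-substituted benzyl ester is too hindered for transesterification.

Step 9
Reactants: 13 cyclohexane-1,3-dione
Product: 14 3-chlorocyclohex-2-en-1-one
Conditions: (COCl)2, DMF (cat.), CH2Cl2, 0 °C to rt
Reagents that add atoms: oxalyl chloride O=C(Cl)C(=O)Cl
Why: The enol of the dione behaves as a vinylogous carboxylic acid, and oxalyl chloride converts it into the vinylogous acid chloride with loss of gases only.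

Step 10
Reactants: 12 ring B phenol; 14 3-chlorocyclohex-2-en-1-one
Product: 15 benzyl 2-(benzyloxy)-6-heptyl-5-methoxy-4-[(3-oxocyclohex-1-en-1-yl)oxy]benzoate
Conditions: K2CO3, DMF, rt to 50 °C
Reagents that add atoms: none
Why: Addition–elimination (nucleophilic vinylic substitution) of the phenoxide on the beta-chloroenone should be easy, because the phenol is acidified by its para ester and has only one ortho substituent.

Step 11
Reactants: 15 aryloxy enone
Product: 17 benzyl 2-(benzyloxy)-6-heptyl-5-methoxy-4-{[3-(trimethylsilyloxy)cyclohexa-1,3-dien-1-yl]oxy}benzoate, via lithium dienolate 16 (not isolated)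
Conditions: Me3SiCl (1.5 equiv, present from the start), LiN(i-Pr)2 (1.1 equiv), THF, −78 °C; evaporation, pentane, filtration under Ar, used crude
Reagents that add atoms: chlorotrimethylsilane C[Si](C)(C)Cl
Why: Kinetic alpha-prime deprotonation of a vinylogous ester, the regiochemistry of Stork–Danheiser chemistry, gives the cross-conjugated dienolate 16, which the silyl chloride already present traps on oxygen before the base can touch the benzylic CH2 ortho to the ring B ester.

Step 12
Reactants: 18 dec-2-ynoic acid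
Product: 19 benzyl dec-2-ynoate
Conditions: BnBr, KHCO3, DMF, rt
Reagents that add atoms: benzyl bromide BrCc1ccccc1
Why: SN2 alkylation of the carboxylate proceeds under hydrogencarbonate conditions that are too mild to isomerise the alkyne into an allene.

Step 13
Reactants: 17 1-aryloxy-3-silyloxydiene; 19 benzyl dec-2-ynoate (3 equiv)
Product: 22 benzyl 2-(benzyloxy)-4-[2-(benzyloxycarbonyl)-3-heptyl-5-hydroxyphenoxy]-6-heptyl-5-methoxybenzoate, via bicyclo[2.2.2]octadiene adduct 20 (not isolated), via aryl trimethylsilyl ether 21 (not isolated)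
Conditions: minimal mesitylene, silylated sealed tube, Ar, 180 °C; then 1 M HCl, THF, rt
Reagents that add atoms: none
Why: This is a thermal Alder–Rickert sequence that opens with a concerted but asynchronous (4+2) cycloaddition, in which the unsubstituted diene terminus (future C5), made nucleophilic by both the aryloxy and the silyloxy donor, bonds ahead to the heptyl-bearing beta carbon of 19 (C5–C6) while the aryloxy-bearing terminus closes onto the alpha carbon (C1–C2). One six-membered carbocycle is closed by intermolecular (4+2) ring formation to give 20, whose CH2CH2 bridge then leaves as ethylene in a retro-Diels–Alder step driven by aromatisation, so ring A needs neither elimination nor oxidant. The closest known reaction type is the preparation of 6-alkylresorcylates from 1-alkoxy-3-silyloxycyclohexa-1,3-dienes and 2-alkynoates. The only selectivity needed is regioselectivity, and the matched polarisation of diene and ynoate secures it by placing the ester next to the aryloxy carbon. No stereocentre survives, because both bridgeheads of racemic 20 become sp2 carbons, and an aryloxy group on a bridgehead cannot be lost as phenol 12. Dilute acid finally cleaves the aryl silyl ether 21 to phenol 22.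

Step 14
Reactants: 22 ring A phenol
Product: 23 benzyl 2-(benzyloxy)-4-[2-(benzyloxycarbonyl)-3-heptyl-5-methoxyphenoxy]-6-heptyl-5-methoxybenzoate
Conditions: MeI, K2CO3, acetone, reflux
Reagents that add atoms: iodomethane CI
Why: Williamson methylation meets a single free phenol, which is acidified by its para ester, so no selectivity question arises.

Step 15
Reactants: 23 tribenzyl dimethyl ether
Product: 24 4-(2-carboxy-3-heptyl-5-methoxyphenoxy)-6-heptyl-2-hydroxy-5-methoxybenzoic acid (target)
Conditions: H2 (1 atm), 10% Pd/C, EtOAc–EtOH, rt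
Reagents that add atoms: none
Why: Catalytic hydrogenolysis cleaves the two benzyl esters and the benzyl ether in one neutral operation at room temperature, which spares the diaryl ether, the methyl ethers and the acid groups that could decarboxylate on heating.

Compound list
1 | 5-heptylbenzene-1,3-diol | CCCCCCCc1cc(O)cc(O)c1 | starting material
2 | [(2-heptyl-4,6-dihydroxyphenyl)methylidene]dimethylammonium dichlorophosphate | CCCCCCCc1cc(O)cc(O)c1C=[N+](C)C.[O-]P(=O)(Cl)Cl | intermediate
3 | 2-heptyl-4,6-dihydroxybenzaldehyde | CCCCCCCc1cc(O)cc(O)c1C=O | intermediate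
4 | 4-(benzyloxy)-2-heptyl-6-hydroxybenzaldehyde | CCCCCCCc1cc(OCc2ccccc2)cc(O)c1C=O | intermediate
5 | 4-(benzyloxy)-2-heptyl-6-(methoxymethoxy)benzaldehyde | CCCCCCCc1cc(OCc2ccccc2)cc(OCOC)c1C=O | intermediate
6 | 4-(benzyloxy)-2-heptyl-6-(methoxymethoxy)phenyl formate | CCCCCCCc1cc(OCc2ccccc2)cc(OCOC)c1OC=O | intermediate
7 | 4-(benzyloxy)-2-heptyl-6-(methoxymethoxy)phenol | CCCCCCCc1cc(OCc2ccccc2)cc(OCOC)c1O | intermediate
8 | 5-(benzyloxy)-1-heptyl-2-methoxy-3-(methoxymethoxy)benzene | CCCCCCCc1cc(OCc2ccccc2)cc(OCOC)c1OC | intermediate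
9 | 1-(benzyloxy)-2-bromo-3-heptyl-4-methoxy-5-(methoxymethoxy)benzene | CCCCCCCc1c(Br)c(OCc2ccccc2)cc(OCOC)c1OC | intermediate
10 | [2-(benzyloxy)-6-heptyl-5-methoxy-4-(methoxymethoxy)phenyl]lithium | CCCCCCCc1c([Li])c(OCc2ccccc2)cc(OCOC)c1OC | intermediate
11 | benzyl 2-(benzyloxy)-6-heptyl-5-methoxy-4-(methoxymethoxy)benzoate | CCCCCCCc1c(C(=O)OCc2ccccc2)c(OCc2ccccc2)cc(OCOC)c1OC | intermediate
12 | benzyl 2-(benzyloxy)-6-heptyl-4-hydroxy-5-methoxybenzoate | CCCCCCCc1c(C(=O)OCc2ccccc2)c(OCc2ccccc2)cc(O)c1OC | intermediate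
13 | cyclohexane-1,3-dione | O=C1CCCC(=O)C1 | starting material
14 | 3-chlorocyclohex-2-en-1-one | O=C1C=C(Cl)CCC1 | intermediate
15 | benzyl 2-(benzyloxy)-6-heptyl-5-methoxy-4-[(3-oxocyclohex-1-en-1-yl)oxy]benzoate | O=C1C=C(Oc2cc(OCc3ccccc3)c(C(=O)OCc3ccccc3)c(CCCCCCC)c2OC)CCC1 | intermediate
16 | lithium cross-conjugated dienolate of 15 | [Li]OC1=CCCC(Oc2cc(OCc3ccccc3)c(C(=O)OCc3ccccc3)c(CCCCCCC)c2OC)=C1 | intermediate
17 | benzyl 2-(benzyloxy)-6-heptyl-5-methoxy-4-{[3-(trimethylsilyloxy)cyclohexa-1,3-dien-1-yl]oxy}benzoate | C[Si](C)(C)OC1=CCCC(Oc2cc(OCc3ccccc3)c(C(=O)OCc3ccccc3)c(CCCCCCC)c2OC)=C1 | intermediate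
18 | dec-2-ynoic acid | CCCCCCCC#CC(=O)O | starting material
19 | benzyl dec-2-ynoate | CCCCCCCC#CC(=O)OCc1ccccc1 | intermediate
20 | benzyl 1-(ring B aryloxy)-3-heptyl-5-(trimethylsilyloxy)bicyclo[2.2.2]octa-2,5-diene-2-carboxylate (racemic, no descriptors) | C[Si](C)(C)OC1=CC2(Oc3cc(OCc4ccccc4)c(C(=O)OCc4ccccc4)c(CCCCCCC)c3OC)CCC1C(CCCCCCC)=C2C(=O)OCc1ccccc1 | intermediate
21 | benzyl 2-(benzyloxy)-4-[2-(benzyloxycarbonyl)-3-heptyl-5-(trimethylsilyloxy)phenoxy]-6-heptyl-5-methoxybenzoate | CCCCCCCc1cc(O[Si](C)(C)C)cc(Oc2cc(OCc3ccccc3)c(C(=O)OCc3ccccc3)c(CCCCCCC)c2OC)c1C(=O)OCc1ccccc1 | intermediate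
22 | benzyl 2-(benzyloxy)-4-[2-(benzyloxycarbonyl)-3-heptyl-5-hydroxyphenoxy]-6-heptyl-5-methoxybenzoate | CCCCCCCc1cc(O)cc(Oc2cc(OCc3ccccc3)c(C(=O)OCc3ccccc3)c(CCCCCCC)c2OC)c1C(=O)OCc1ccccc1 | intermediate
23 | benzyl 2-(benzyloxy)-4-[2-(benzyloxycarbonyl)-3-heptyl-5-methoxyphenoxy]-6-heptyl-5-methoxybenzoate | CCCCCCCc1cc(OC)cc(Oc2cc(OCc3ccccc3)c(C(=O)OCc3ccccc3)c(CCCCCCC)c2OC)c1C(=O)OCc1ccccc1 | intermediate
24 | 4-(2-carboxy-3-heptyl-5-methoxyphenoxy)-6-heptyl-2-hydroxy-5-methoxybenzoic acid | CCCCCCCc1cc(OC)cc(Oc2cc(O)c(C(=O)O)c(CCCCCCC)c2OC)c1C(=O)O | target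

Total step count: 15. Longest linear sequence: 13 (steps 1 to 8, 10, 11, 13, 14, 15).

Steps most likely to fail

Step 13. A beta-alkyl ynoate is a sluggish dienophile. At the temperature needed, the diene may drift through [1,5]-hydrogen shifts, revert to the enone by adventitious protodesilylation, or oligomerise before it is consumed.
- The fallback sets out from 3 and 12 and returns at 23. It builds ring A as a separate arene and closes the ether bond by palladium-catalysed C–O coupling.
- Aldehyde 3 is methylated at its non-chelated hydroxyl (MeI, K2CO3, acetone) to 2-heptyl-6-hydroxy-4-methoxybenzaldehyde F1.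
- Pinnick oxidation (NaClO2, NaH2PO4, 2-methylbut-2-ene) gives 2-heptyl-6-hydroxy-4-methoxybenzoic acid F2.
- BnBr and KHCO3 give benzyl 2-heptyl-6-hydroxy-4-methoxybenzoate F3.
- Tf2O and pyridine give benzyl 2-heptyl-4-methoxy-6-(trifluoromethylsulfonyloxy)benzoate F4.
- Slow addition of F4 to 12 with Pd(OAc)2, t-BuXPhos and K3PO4 in toluene at 100 °C should give 23 directly.

Step 11. Competing deprotonation at the benzylic CH2 next to the ring B ester could erode the material. So could hydrolysis of the trimethylsilyl dienol ether during isolation of a compound that can be neither distilled nor chromatographed.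
- The fallback sets out from 15 and returns at 22. It replaces the transient silyl group by a robust one that is removed in a separate fluoride step.
- The weaker base LiN(SiMe3)2 (THF, −78 °C) followed by t-BuMe2SiOTf gives benzyl 2-(benzyloxy)-4-{[3-(tert-butyldimethylsilyloxy)cyclohexa-1,3-dien-1-yl]oxy}-6-heptyl-5-methoxybenzoate F5. This compound can be purified on silica deactivated with Et3N.
- Heating with 19 leads through the tert-butyldimethylsilyloxy bicyclo[2.2.2]octadiene adduct F6 to the aryl tert-butyldimethylsilyl ether F7.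
- Bu4NF in THF converts F7 into 22.

Step 7. The crowded aryllithium may be quenched by proton transfer from the neighbouring benzylic OCH2, with Wittig-type rearrangement, or may acylate incompletely.
- The fallback sets out from 8 and returns at 12. It bypasses steps 6 to 8 and replaces halogen–metal exchange by electrophilic formylation and oxidation.
- HCl in MeOH removes the acetal to give 5-(benzyloxy)-3-heptyl-2-methoxyphenol F8.
- Vilsmeier–Haack formylation para to the free hydroxyl gives 2-(benzyloxy)-6-heptyl-4-hydroxy-5-methoxybenzaldehyde F9.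
- Pinnick oxidation with a chlorine scavenger gives 2-(benzyloxy)-6-heptyl-4-hydroxy-5-methoxybenzoic acid F10.
- BnBr with one equivalent of KHCO3 alkylates only the carboxylate and gives 12.

Further compounds
F1 | step 13 | 2-heptyl-6-hydroxy-4-methoxybenzaldehyde | CCCCCCCc1cc(OC)cc(O)c1C=O
F2 | step 13 | 2-heptyl-6-hydroxy-4-methoxybenzoic acid | CCCCCCCc1cc(OC)cc(O)c1C(=O)O
F3 | step 13 | benzyl 2-heptyl-6-hydroxy-4-methoxybenzoate | CCCCCCCc1cc(OC)cc(O)c1C(=O)OCc1ccccc1
F4 | step 13 | benzyl 2-heptyl-4-methoxy-6-(trifluoromethylsulfonyloxy)benzoate | CCCCCCCc1cc(OC)cc(OS(=O)(=O)C(F)(F)F)c1C(=O)OCc1ccccc1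
F5 | step 11 | benzyl 2-(benzyloxy)-4-{[3-(tert-butyldimethylsilyloxy)cyclohexa-1,3-dien-1-yl]oxy}-6-heptyl-5-methoxybenzoate | CC(C)(C)[Si](C)(C)OC1=CCCC(Oc2cc(OCc3ccccc3)c(C(=O)OCc3ccccc3)c(CCCCCCC)c2OC)=C1
F6 | step 11 | tert-butyldimethylsilyloxy bicyclo[2.2.2]octadiene adduct (racemic) | CC(C)(C)[Si](C)(C)OC1=CC2(Oc3cc(OCc4ccccc4)c(C(=O)OCc4ccccc4)c(CCCCCCC)c3OC)CCC1C(CCCCCCC)=C2C(=O)OCc1ccccc1
F7 | step 11 | aryl tert-butyldimethylsilyl ether of 22 | CCCCCCCc1cc(O[Si](C)(C)C(C)(C)C)cc(Oc2cc(OCc3ccccc3)c(C(=O)OCc3ccccc3)c(CCCCCCC)c2OC)c1C(=O)OCc1ccccc1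
F8 | step 7 | 5-(benzyloxy)-3-heptyl-2-methoxyphenol | CCCCCCCc1cc(OCc2ccccc2)cc(O)c1OC
F9 | step 7 | 2-(benzyloxy)-6-heptyl-4-hydroxy-5-methoxybenzaldehyde | CCCCCCCc1c(C=O)c(OCc2ccccc2)cc(O)c1OC
F10 | step 7 | 2-(benzyloxy)-6-heptyl-4-hydroxy-5-methoxybenzoic acid | CCCCCCCc1c(C(=O)O)c(OCc2ccccc2)cc(O)c1OC
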